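The route rests on cutting the ether bond between the ring C oxygen and the ring B carbon ortho to the ring B hydroxyl, with ring B carried as a cyclohexanone. Ring B holds its hydroxyl carbon para to the bridge carbon and ortho to the ether carbon; read as a 4-alkylcyclohexanone (C1 = hydroxyl carbon), its C2 and C6 are mirror-related, so monobromination can only label the future ether carbon. The precursor is the open-chain A–D biaryl bearing a free ring C phenol and a trans-2-bromo-4-alkylcyclohexanone. Phenoxide displacement of bromide makes the O–C2 bond and the 16-membered ring at once; dehydrogenation and demethylation finish the synthesis.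

Key step: step 10

Assumption: the target SMILES assigns no configuration to the A–D biaryl axis, so the axis is left uncontrolled. Every intermediate with stereocentres is racemic, its SMILES shows relative configuration only, and rotamers or diastereomers about the axis are carried on together.

Step 1
Reactants: 1 4-(benzyloxy)benzyl chloride
Product: 2 diethyl [4-(benzyloxy)benzyl]phosphonate
Conditions: P(OEt)3 (neat), 140 °C
Reagents that add atoms: triethyl phosphite, CCOP(OCC)OCC
Why: Michaelis–Arbuzov reaction, in which the reactive benzylic chloride alkylates phosphorus and chloride then removes one ethyl group, under neutral conditions that leave the benzyl ether untouched.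

Step 2
Reactants: 2 diethyl [4-(benzyloxy)benzyl]phosphonate; 3 2-bromo-3-methoxybenzaldehyde
Product: 4 (E)-1-{2-[4-(benzyloxy)phenyl]ethenyl}-2-bromo-3-methoxybenzene
Conditions: KOtBu (added to 2 + 3), THF, 0 °C to rt
Reagents that add atoms: none
Why: Horner–Wadsworth–Emmons olefination of a non-enolisable aldehyde with a benzylic phosphonate should give mainly the E-stilbene, a geometry that step 7 erases, with a water-soluble phosphate as the only phosphorus waste.

Step 3
Reactants: 4 (E)-1-{2-[4-(benzyloxy)phenyl]ethenyl}-2-bromo-3-methoxybenzene; 5 2-formyl-4-methoxyphenylboronic acid (1.5 equiv)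
Product: 6 2'-{(E)-2-[4-(benzyloxy)phenyl]ethenyl}-4,6'-dimethoxybiphenyl-2-carbaldehyde
Conditions: Pd(OAc)2 (cat.), SPhos, K3PO4, toluene–H2O, 90 °C
Reagents that add atoms: none
Why: Suzuki–Miyaura coupling, in which the bulky electron-rich biarylphosphine speeds oxidative addition and reductive elimination at the doubly ortho-substituted bromide enough to outrun protodeboronation of the ortho-formyl boronic acid.

Step 4
Reactants: 7 (1,4-dioxaspiro[4.5]decan-8-yl)methanol
Product: 8 8-(iodomethyl)-1,4-dioxaspiro[4.5]decane
Conditions: I2, PPh3, imidazole, CH2Cl2, 0 °C to rt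
Reagents that add atoms: iodine, II
Why: Appel-type iodination of an unhindered primary alcohol by SN2 attack of iodide on the alkoxyphosphonium ion, with imidazole keeping the medium non-acidic for the ketal.

Step 5
Reactants: 8 8-(iodomethyl)-1,4-dioxaspiro[4.5]decane
Product: 9 (1,4-dioxaspiro[4.5]decan-8-ylmethyl)triphenylphosphonium iodide
Conditions: PPh3, MeCN, reflux
Reagents that add atoms: triphenylphosphine, c1ccc(cc1)P(c1ccccc1)c1ccccc1
Why: SN2 quaternisation of the phosphine by a primary iodide, which for cyclohexylmethyl halides needs only prolonged heating and gives a salt that crystallises.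

Step 6
Reactants: 9 (1,4-dioxaspiro[4.5]decan-8-ylmethyl)triphenylphosphonium iodide; 6 2'-{(E)-2-[4-(benzyloxy)phenyl]ethenyl}-4,6'-dimethoxybiphenyl-2-carbaldehyde
Product: 11 8-[(Z)-2-(2'-{(E)-2-[4-(benzyloxy)phenyl]ethenyl}-4,6'-dimethoxybiphenyl-2-yl)ethenyl]-1,4-dioxaspiro[4.5]decane, via phosphorus ylide 10 (not isolated)
Conditions: NaN(SiMe3)2, THF, 0 °C; then 6, −78 °C to rt
Reagents that add atoms: none
Why: Wittig olefination with a non-stabilised ylide, which adds readily even to an ortho-biaryl aldehyde and should favour the Z-alkene, a geometry of no consequence because step 7 saturates it.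

Step 7
Reactants: 11 8-[(Z)-2-(2'-{(E)-2-[4-(benzyloxy)phenyl]ethenyl}-4,6'-dimethoxybiphenyl-2-yl)ethenyl]-1,4-dioxaspiro[4.5]decane
Product: 12 4-[2-(2'-[2-(1,4-dioxaspiro[4.5]decan-8-yl)ethyl]-4',6-dimethoxybiphenyl-2-yl)ethyl]phenol
Conditions: H2 (1 atm), Pd/C, EtOAc–EtOH, rt
Reagents that add atoms: none
Why: Heterogeneous catalytic hydrogenation saturates both styrenic alkenes and hydrogenolyses the benzyl ether in one operation, while the methyl ethers, the ketal and the arenes are inert at this pressure.

Step 8
Reactants: 12 4-[2-(2'-[2-(1,4-dioxaspiro[4.5]decan-8-yl)ethyl]-4',6-dimethoxybiphenyl-2-yl)ethyl]phenol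
Product: 13 4-(2-{2'-[2-(4-hydroxyphenyl)ethyl]-4,6'-dimethoxybiphenyl-2-yl}ethyl)cyclohexanone
Conditions: 1 M HCl, THF, rt
Reagents that add atoms: water, O
Why: Acid-catalysed ketal hydrolysis through the oxocarbenium ion, to which the phenol and the aryl methyl ethers are indifferent.

Step 9
Reactants: 13 4-(2-{2'-[2-(4-hydroxyphenyl)ethyl]-4,6'-dimethoxybiphenyl-2-yl}ethyl)cyclohexanone
Product: 16 rac-trans-2-bromo-4-(2-{2'-[2-(4-hydroxyphenyl)ethyl]-4,6'-dimethoxybiphenyl-2-yl}ethyl)cyclohexanone [(2S,4R) drawn], via bis-silyl enol ether 14 (not isolated), via O-silyl bromoketone 15 (not isolated)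
Conditions: Me3SiOTf (2.4 equiv), Et3N, CH2Cl2, 0 °C; cold NaHCO3 wash, concentrate; NBS (1.0 equiv), THF, −78 °C; then 1 M HCl, THF, 0 °C
Reagents that add atoms: N-bromosuccinimide, O=C1CCC(=O)N1Br; trimethylsilyl triflate, C[Si](C)(C)OS(=O)(=O)C(F)(F)F (its silyl groups appear only in 14 and 15)
Why: Soft enolisation and silylation caps the phenol and gives the single possible silyl enol ether, by far the most nucleophilic pi system present, so electrophilic alpha-bromination with one equivalent of NBS should strike it alone by axial attack on the half-chair with the C4 chain equatorial (trans, axial Br), and dilute acid then frees the phenol without exposing the bromoketone to base or fluoride.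

Step 10
Reactants: 16 rac-trans-2-bromo-4-(2-{2'-[2-(4-hydroxyphenyl)ethyl]-4,6'-dimethoxybiphenyl-2-yl}ethyl)cyclohexanone
Product: 17 macrocyclic cis-2-aryloxy-4-alkylcyclohexanone, the 16-membered ring with ring B as a cyclohexanone and rings A and D as methyl ethers [racemic, (2R,4R) in cyclohexanone numbering drawn]
Conditions: Cs2CO3 (dried, 3 equiv), 4 Å MS, MeCN, 40 °C, syringe-pump addition of 16 (about 1 mM final), Ar
Reagents that add atoms: none
Why: Cs2CO3 deprotonates only the ring C phenol, which is far more acidic than the ketone alpha-hydrogens, and the caesium phenoxide attacks C2 anti to bromine in an SN2 displacement that the neighbouring carbonyl pi* orbital accelerates, best of all for the axial C–Br bond of the trans isomer. The closest known reaction type is the Williamson-type O-alkylation of phenoxides with 2-halocyclohexanones, run here intramolecularly as a high-dilution macroetherification. The ring closes in the 16-exo-tet mode, with bromide departing outside the new ring. The new C2 stereocentre arises by inversion, so the trans bromide should give the cis, diequatorial aryloxy ketone, whose two equatorial bonds diverge much like the meta bonds of the future ring B; epimerisation through the enol is harmless because C2 and C4 both become sp2 in step 11. The step needs O-alkylation to outrun loss of HBr, Favorskii contraction, C-alkylation and oligomerisation, and this is served by the absence of alkoxide and hydroxide, by a weakly basic yet strongly nucleophilic phenoxide in a dipolar aprotic solvent, by a side chain at C4 lying on the face from which the oxygen must arrive, and by slow addition that keeps free 16 very dilute.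

Step 11
Reactants: 17 macrocyclic cis-2-aryloxy-4-alkylcyclohexanone
Product: 19 dimethyl ether of the target (ring B free phenol, methoxy groups on rings A and D), via macrocyclic enone 18 (not isolated)
Conditions: Pd(OCOCF3)2 (10 mol %), 2-(dimethylamino)pyridine (20 mol %), TsOH·H2O (40 mol %), O2 (1 atm), DMSO, 80 °C
Reagents that add atoms: none
Why: Palladium-catalysed aerobic dehydrogenation of a cyclohexanone to a phenol, in which divalent palladium forms an enolate at the unhindered C6, beta-hydride elimination should give enone 18, a second cycle aromatises ring B with loss of both stereocentres, and O2 returns zerovalent palladium to the divalent state.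

Step 12
Reactants: 19 dimethyl ether of the target
Product: 20 target
Conditions: BBr3 (6 equiv), CH2Cl2, −78 °C to rt; then H2O
Reagents that add atoms: none
Why: Lewis-acid ether cleavage, in which BBr3 binds each methoxy oxygen and bromide removes the methyl group by SN2, whereas the diaryl ether offers no sp3 carbon to attack and survives.

Compound list
1 | 4-(benzyloxy)benzyl chloride | ClCc1ccc(OCc2ccccc2)cc1 | starting material
2 | diethyl [4-(benzyloxy)benzyl]phosphonate | CCOP(=O)(Cc1ccc(OCc2ccccc2)cc1)OCC | intermediate
3 | 2-bromo-3-methoxybenzaldehyde | COc1cccc(C=O)c1Br | starting material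
4 | (E)-1-{2-[4-(benzyloxy)phenyl]ethenyl}-2-bromo-3-methoxybenzene | COc1cccc(/C=C/c2ccc(OCc3ccccc3)cc2)c1Br | intermediate
5 | 2-formyl-4-methoxyphenylboronic acid | COc1ccc(B(O)O)c(C=O)c1 | starting material
6 | 2'-{(E)-2-[4-(benzyloxy)phenyl]ethenyl}-4,6'-dimethoxybiphenyl-2-carbaldehyde | COc1ccc(c(C=O)c1)-c1c(OC)cccc1/C=C/c1ccc(OCc2ccccc2)cc1 | intermediate
7 | (1,4-dioxaspiro[4.5]decan-8-yl)methanol | OCC1CCC2(CC1)OCCO2 | starting material
8 | 8-(iodomethyl)-1,4-dioxaspiro[4.5]decane | ICC1CCC2(CC1)OCCO2 | intermediate
9 | (1,4-dioxaspiro[4.5]decan-8-ylmethyl)triphenylphosphonium iodide | [I-].C(C1CCC2(CC1)OCCO2)[P+](c1ccccc1)(c1ccccc1)c1ccccc1 | intermediate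
10 | (1,4-dioxaspiro[4.5]decan-8-ylmethylidene)triphenylphosphorane (ylide, not isolated) | C(=P(c1ccccc1)(c1ccccc1)c1ccccc1)C1CCC2(CC1)OCCO2 | intermediate
11 | 8-[(Z)-2-(2'-{(E)-2-[4-(benzyloxy)phenyl]ethenyl}-4,6'-dimethoxybiphenyl-2-yl)ethenyl]-1,4-dioxaspiro[4.5]decane | COc1ccc(c(/C=C\C2CCC3(CC2)OCCO3)c1)-c1c(OC)cccc1/C=C/c1ccc(OCc2ccccc2)cc1 | intermediate
12 | 4-[2-(2'-[2-(1,4-dioxaspiro[4.5]decan-8-yl)ethyl]-4',6-dimethoxybiphenyl-2-yl)ethyl]phenol | COc1ccc(c(CCC2CCC3(CC2)OCCO3)c1)-c1c(OC)cccc1CCc1ccc(O)cc1 | intermediate
13 | 4-(2-{2'-[2-(4-hydroxyphenyl)ethyl]-4,6'-dimethoxybiphenyl-2-yl}ethyl)cyclohexanone | COc1ccc(c(CCC2CCC(=O)CC2)c1)-c1c(OC)cccc1CCc1ccc(O)cc1 | intermediate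
14 | trimethylsilyl enol ether of 13 with the ring C phenol as its trimethylsilyl ether (racemic, not isolated) | COc1ccc(c(CCC2CCC(O[Si](C)(C)C)=CC2)c1)-c1c(OC)cccc1CCc1ccc(O[Si](C)(C)C)cc1 | intermediate
15 | ring C O-trimethylsilyl ether of trans-bromoketone 16 (racemic, not isolated) | C[Si](C)(C)Oc1ccc(cc1)CCc1cccc(OC)c1-c1ccc(OC)cc1CC[C@@H]1CCC(=O)[C@@H](Br)C1 | intermediate
16 | rac-trans-2-bromo-4-(2-{2'-[2-(4-hydroxyphenyl)ethyl]-4,6'-dimethoxybiphenyl-2-yl}ethyl)cyclohexanone, (2S,4R) drawn | Oc1ccc(cc1)CCc1cccc(OC)c1-c1ccc(OC)cc1CC[C@@H]1CCC(=O)[C@@H](Br)C1 | intermediate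
17 | macrocyclic cis-2-aryloxy-4-alkylcyclohexanone (16-membered ring; racemic, (2R,4R) in cyclohexanone numbering drawn) | O=C1CC[C@@H]2C[C@H]1Oc1ccc(cc1)CCc1cccc(OC)c1-c1ccc(OC)cc1CC2 | intermediate
18 | macrocyclic cis-6-aryloxy-4-alkylcyclohex-2-enone (racemic, not isolated) | O=C1C=C[C@@H]2C[C@H]1Oc1ccc(cc1)CCc1cccc(OC)c1-c1ccc(OC)cc1CC2 | intermediate
19 | dimethyl ether of the target (ring B phenol free, rings A and D as methyl ethers) | Oc1ccc2cc1Oc1ccc(cc1)CCc1cccc(OC)c1-c1ccc(OC)cc1CC2 | intermediate
20 | target | Oc1ccc2c(c1)CCc1ccc(O)c(c1)Oc1ccc(cc1)CCc1cccc(O)c1-2 | target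

Total step count: 12.
Longest linear sequence: 10 steps (steps 1, 2, 3, 6, 7, 8, 9, 10, 11, 12). Steps 4 and 5 form the side branch that joins at step 6.

Steps most likely to fail

Step 10. Base-induced loss of HBr, Favorskii ring contraction or intermolecular etherification may outpace the slow closure of the large ring. The fallback keeps the same O–C2 bond but changes the electrophile from a halide to an epoxide. It sets out from 16 and comes back at 19.
- The elimination is carried out on purpose (LiBr, Li2CO3, DMF, 110 °C) to give the 4-alkylcyclohex-2-enone phenol F1.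
- Weitz–Scheffer epoxidation (H2O2, NaOH, MeOH, 0 °C) should then deliver oxygen anti to the C4 side chain and give the 2,3-epoxy ketone phenol F2.
- With Cs2CO3 in DMF at high dilution and gentle heating, the phenoxide opens the epoxide at the alpha carbon C2, a known route from epoxy ketones and phenols to 2-aryloxy enones. This gives the macrocyclic 2-aryloxy-3-hydroxy ketone F3.
- F3 loses water in the flask to the macrocyclic 2-aryloxycyclohex-2-enone F4.
- This electrophile has no halide to eliminate and cannot contract, and F4 needs only one dehydrogenation under the conditions of step 11 to reach 19.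

Step 11. The reaction may stall after the first dehydrogenation, the catalyst may aggregate to inactive metal, or the electron-rich catechol monoether may be over-oxidised under O2. The fallback replaces the catalytic aerobic process by a stepwise, stoichiometric, anionic one. It sets out from 17 and comes back at 19.
- LiN(iPr)2 in THF at −78 °C followed by N-tert-butylbenzenesulfinimidoyl chloride dehydrogenates the kinetic C6 enolate by S-attack and syn elimination, so that enone 18 can be isolated.
- A second pass on 18 deprotonates the alpha' carbon that bears the aryloxy group. It introduces the last double bond, and ring B aromatises to 19.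
- No oxygen and no metal catalyst are present, and no compound outside the compound list is made (entry F0).

Step 9. The aryl trimethylsilyl ether may hydrolyse early and ring C may then be brominated, a second bromination may occur, or the unprotected bromoketone phenol may decay during purification. The fallback uses a durable phenol protecting group, so that a storable, purifiable bromoketone is made first and the phenol is released last. It sets out from 13 and comes back at 16.
- TBSCl and imidazole in DMF give the ring C tert-butyldimethylsilyl ether ketone F5.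
- LiN(SiMe3)2 and Me3SiCl in THF at −78 °C give its trimethylsilyl enol ether F6.
- NBS at −78 °C converts F6 into the trans-bromoketone silyl ether F7, which can be chromatographed.
- HF·pyridine in THF at 0 °C, an acidic fluoride source that the bromoketone tolerates, then gives 16 for immediate use.

Further compounds
F1 | step 10 | 4-(2-{2'-[2-(4-hydroxyphenyl)ethyl]-4,6'-dimethoxybiphenyl-2-yl}ethyl)cyclohex-2-enone (racemic) | COc1ccc(c(CCC2CCC(=O)C=C2)c1)-c1c(OC)cccc1CCc1ccc(O)cc1
F2 | step 10 | 2,3-epoxy-4-(2-{2'-[2-(4-hydroxyphenyl)ethyl]-4,6'-dimethoxybiphenyl-2-yl}ethyl)cyclohexanone, epoxide trans to the C4 chain (racemic) | Oc1ccc(cc1)CCc1cccc(OC)c1-c1ccc(OC)cc1CC[C@@H]1CCC(=O)[C@H]2O[C@@H]12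
F3 | step 10 | macrocyclic 2-aryloxy-3-hydroxy-4-alkylcyclohexanone, aryloxy cis and hydroxyl trans to the C4 chain (racemic) | O=C1CC[C@@H]2[C@H](O)[C@H]1Oc1ccc(cc1)CCc1cccc(OC)c1-c1ccc(OC)cc1CC2
F4 | step 10 | macrocyclic 2-aryloxy-4-alkylcyclohex-2-enone (racemic) | O=C1CCC2C=C1Oc1ccc(cc1)CCc1cccc(OC)c1-c1ccc(OC)cc1CC2
F0 | step 11 | none | none
F5 | step 9 | 4-(2-{2'-[2-(4-{tert-butyldimethylsilyloxy}phenyl)ethyl]-4,6'-dimethoxybiphenyl-2-yl}ethyl)cyclohexanone | COc1ccc(c(CCC2CCC(=O)CC2)c1)-c1c(OC)cccc1CCc1ccc(O[Si](C)(C)C(C)(C)C)cc1
F6 | step 9 | trimethylsilyl enol ether of F5 (racemic) | COc1ccc(c(CCC2CCC(O[Si](C)(C)C)=CC2)c1)-c1c(OC)cccc1CCc1ccc(O[Si](C)(C)C(C)(C)C)cc1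
F7 | step 9 | ring C tert-butyldimethylsilyl ether of trans-bromoketone 16 (racemic) | CC(C)(C)[Si](C)(C)Oc1ccc(cc1)CCc1cccc(OC)c1-c1ccc(OC)cc1CC[C@@H]1CCC(=O)[C@@H](Br)C1
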